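**Retrosynthetic overview**

1. Numbering: ring B is C10 (quaternary; methyl, vinyl)–C5 (isopropenyl)–C6 (OH)–C7 (bears C11)–C8–C9, and C12 and C13 are the two CH2OAc carbons on C11. The C11 carbinol with its two acetoxymethyl arms is an oxidised 2-propenoate unit, so 25 ⇐ tetraol 24 ⇐ epoxy diol 23 ⇐ allylic diol 22 ⇐ hydroxy ester 21.
2. Feature: in ring B the C6 carbinol next to C7–C11(=C13H2)–C12O2Me is the adduct of a C6 aldehyde with a 2-(methoxycarbonyl)allyl metal that attacks through its γ-carbon C7. The key disconnection is C6–C7, made by cathodic, chromium-catalysed allylation of bromo aldehyde 18.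
3. The trans C6/C7 relationship is encoded in the (E) geometry of the allylic bromide (chain cis to CO2Me, CH2Br trans to the chain). That geometry comes from syn-hydroalumination of ynoate 13, capture with formaldehyde and Appel bromination.
4. C5 and C10 come from the enantioselective boron-dienolate Ireland–Claisen rearrangement of geranyl 3-methylbut-2-enoate. The chain is then cut at the trisubstituted alkene and extended to the ynoate.
5. Ring order: ring B is the only ring and is closed in step 13.

Key step: step 13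

Assumption: the (4R,5R)-diazaborolidine bromide is taken as the enantiomer that leads to the (2S,3S)-acid 6; if the sense of induction were the opposite, the equally available (4S,5S)-reagent would be used and nothing else would change.

**Route**

Step 1
Reactants: 1 geraniol, (2E)-3,7-dimethylocta-2,6-dien-1-ol; 2 3-methylbut-2-enoic acid
Product: 3 (2E)-3,7-dimethylocta-2,6-dien-1-yl 3-methylbut-2-enoate
Conditions: DCC, DMAP (5 mol%), CH2Cl2, 0 °C to rt
Reagents that add atoms: none
Why: Steglich esterification acylates the primary allylic alcohol under neutral conditions, and the low DMAP loading at 0 °C should keep the acyl unit conjugated.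

Step 2
Reactants: 3 (2E)-3,7-dimethylocta-2,6-dien-1-yl 3-methylbut-2-enoate
Product: 6 (2S,3S)-3-ethenyl-3,7-dimethyl-2-(prop-1-en-2-yl)oct-6-enoic acid, via boron dienolate 4 (not isolated), via boron carboxylate 5 (not isolated)
Conditions: (4R,5R)-2-bromo-1,3-bis{[3,5-bis(trifluoromethyl)phenyl]sulfonyl}-4,5-diphenyl-1,3,2-diazaborolidine (1.2 equiv, from the bis-sulfonamide and BBr3), Et3N, toluene–hexane, −78 °C to 4 °C; aq work-up
Reagents that add atoms: none
Why: Enantioselective boron-mediated Ireland–Claisen rearrangement: γ-deprotonation of the boron-complexed ester in its s-trans form gives the dienolate with isopropenyl cis to the allylic oxygen, which rearranges through a chair in which the (E)-alkene holds the homoprenyl chain equatorial and the methyl axial, fixing the C5/C10 relative configuration, while the C2-symmetric diazaborolidine selects the face and sets both centres as S.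

Step 3
Reactants: 6 (2S,3S)-3-ethenyl-3,7-dimethyl-2-(prop-1-en-2-yl)oct-6-enoic acid
Product: 7 (2S,3S)-3-ethenyl-3,7-dimethyl-2-(prop-1-en-2-yl)oct-6-en-1-ol
Conditions: LiAlH4, THF, 0 °C to reflux; aq NaOH work-up
Reagents that add atoms: none
Why: Hydride reduction of the carboxylic acid gives the primary alcohol; the α-centre is held as a carboxylate and should not epimerise, and isolated alkenes are inert.

Step 4
Reactants: 7 (2S,3S)-3-ethenyl-3,7-dimethyl-2-(prop-1-en-2-yl)oct-6-en-1-ol
Product: 8 tert-butyl{[(2S,3S)-3-ethenyl-3,7-dimethyl-2-(prop-1-en-2-yl)oct-6-en-1-yl]oxy}dimethylsilane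
Conditions: TBSCl, imidazole, DMF, rt
Reagents that add atoms: tert-butyldimethylsilyl chloride, CC(C)(C)[Si](C)(C)Cl
Why: Standard silylation of a primary alcohol masks C6–OH for the basic and organometallic steps that follow.

Step 5
Reactants: 8 tert-butyl{[(2S,3S)-3-ethenyl-3,7-dimethyl-2-(prop-1-en-2-yl)oct-6-en-1-yl]oxy}dimethylsilane
Product: 9 tert-butyl{[(2S,3S)-5-(3,3-dimethyloxiran-2-yl)-3-ethenyl-3-methyl-2-(prop-1-en-2-yl)pentyl]oxy}dimethylsilane (both epimers at the oxirane CH)
Conditions: 3-chloroperoxybenzoic acid (1.0 equiv), NaHCO3, CH2Cl2, −20 °C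
Reagents that add atoms: 3-chloroperoxybenzoic acid, OOC(=O)c1cccc(Cl)c1
Why: Prilezhaev epoxidation is electrophilic, so with one equivalent at low temperature the trisubstituted alkene should react ahead of the hindered 1,1-disubstituted and monosubstituted alkenes; the new oxirane centre is removed in step 6.

Step 6
Reactants: 9 tert-butyl{[(2S,3S)-5-(3,3-dimethyloxiran-2-yl)-3-ethenyl-3-methyl-2-(prop-1-en-2-yl)pentyl]oxy}dimethylsilane
Product: 10 (4S,5S)-5-{[(tert-butyldimethylsilyl)oxy]methyl}-4-ethenyl-4,6-dimethylhept-6-enal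
Conditions: H5IO6, THF–Et2O, 0 °C
Reagents that add atoms: none
Why: Periodic acid opens the epoxide with water at the tertiary carbon and cleaves the resulting glycol (Malaprade reaction), so the aldehyde keeps the epoxide oxygen and acetone is lost; the primary silyl ether should survive the short, cold exposure.

Step 7
Reactants: 10 (4S,5S)-5-{[(tert-butyldimethylsilyl)oxy]methyl}-4-ethenyl-4,6-dimethylhept-6-enal
Product: 11 tert-butyl{[(2S,3S)-3-ethenyl-3-methyl-2-(prop-1-en-2-yl)hept-6-yn-1-yl]oxy}dimethylsilane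
Conditions: dimethyl (1-diazo-2-oxopropyl)phosphonate, K2CO3, MeOH, 0 °C to rt
Reagents that add atoms: dimethyl (1-diazo-2-oxopropyl)phosphonate, COP(=O)(OC)C(=[N+]=[N-])C(C)=O
Why: Seyferth–Gilbert homologation with the Ohira–Bestmann reagent converts the aldehyde, which has no stereocentre at its α-carbon, into the terminal alkyne under mild carbonate conditions that leave the silyl ether intact.

Step 8
Reactants: 11 tert-butyl{[(2S,3S)-3-ethenyl-3-methyl-2-(prop-1-en-2-yl)hept-6-yn-1-yl]oxy}dimethylsilane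
Product: 13 methyl (6S,7S)-7-{[(tert-butyldimethylsilyl)oxy]methyl}-6-ethenyl-6,8-dimethylnon-8-en-2-ynoate, via lithium acetylide 12 (not isolated)
Conditions: n-BuLi, THF, −78 °C; then ClCO2Me, −78 to 0 °C
Reagents that add atoms: methyl chloroformate, COC(Cl)=O
Why: Deprotonation of the terminal alkyne and C-acylation of the acetylide with the chloroformate is the standard route to alk-2-ynoates.

Step 9
Reactants: 13 methyl (6S,7S)-7-{[(tert-butyldimethylsilyl)oxy]methyl}-6-ethenyl-6,8-dimethylnon-8-en-2-ynoate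
Product: 15 methyl (2Z,6S,7S)-7-{[(tert-butyldimethylsilyl)oxy]methyl}-6-ethenyl-2-(hydroxymethyl)-6,8-dimethylnona-2,8-dienoate, via vinylalane 14 (not isolated)
Conditions: i-Bu2AlH, HMPA, THF, 0 °C; then CH2O (gas, from cracked paraformaldehyde), 0 °C to rt
Reagents that add atoms: formaldehyde, C=O
Why: Conjugate syn-hydroalumination of the ynoate by the i-Bu2AlH–HMPA complex puts H on the β-carbon and aluminium on the α-carbon on the same side, so the chain ends cis to the ester, and the α-alumino acrylate adds to formaldehyde with retention (vinylalumination of an aldehyde), leaving CH2OH trans to the chain.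

Step 10
Reactants: 15 methyl (2Z,6S,7S)-7-{[(tert-butyldimethylsilyl)oxy]methyl}-6-ethenyl-2-(hydroxymethyl)-6,8-dimethylnona-2,8-dienoate
Product: 16 methyl (2E,6S,7S)-2-(bromomethyl)-7-{[(tert-butyldimethylsilyl)oxy]methyl}-6-ethenyl-6,8-dimethylnona-2,8-dienoate
Conditions: CBr4, PPh3, CH2Cl2, −20 to 0 °C
Reagents that add atoms: tetrabromomethane, BrC(Br)(Br)Br
Why: The Appel reaction displaces the alkoxyphosphonium at the primary allylic carbon without moving the alkene (the descriptor changes to E only because CH2Br outranks CO2Me), and the low temperature and short time should suppress bromide-induced allylic scrambling of the geometry.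

Step 11
Reactants: 16 methyl (2E,6S,7S)-2-(bromomethyl)-7-{[(tert-butyldimethylsilyl)oxy]methyl}-6-ethenyl-6,8-dimethylnona-2,8-dienoate
Product: 17 methyl (2E,6S,7S)-2-(bromomethyl)-6-ethenyl-7-(hydroxymethyl)-6,8-dimethylnona-2,8-dienoate
Conditions: aq HF (48%), MeCN, 0 °C
Reagents that add atoms: none
Why: Desilylation with aqueous HF cleaves the primary silyl ether in a medium that is neither basic nor strongly nucleophilic, which the allylic bromide and the methyl ester should tolerate.

Step 12
Reactants: 17 methyl (2E,6S,7S)-2-(bromomethyl)-6-ethenyl-7-(hydroxymethyl)-6,8-dimethylnona-2,8-dienoate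
Product: 18 methyl (2E,6S,7S)-2-(bromomethyl)-6-ethenyl-7-formyl-6,8-dimethylnona-2,8-dienoate
Conditions: Dess–Martin periodinane, NaHCO3, CH2Cl2, 0 °C; used without chromatography
Reagents that add atoms: none
Why: Dess–Martin oxidation gives the aldehyde without amine base, so the α-centre C5, which is also allylic, should neither epimerise nor let the isopropenyl alkene move into conjugation.

Step 13
Reactants: 18 methyl (2E,6S,7S)-2-(bromomethyl)-6-ethenyl-7-formyl-6,8-dimethylnona-2,8-dienoate
Product: 21 methyl 2-[(1S,2S,3S,4S)-4-ethenyl-2-hydroxy-4-methyl-3-(prop-1-en-2-yl)cyclohexyl]prop-2-enoate, via allylchromium dichloride 19 (not isolated), via trimethylsilyl ether 20 (not isolated)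
Conditions: CrCl2 (10 mol%), Me3SiCl (2.5 equiv), Et4NOTs (0.1 M), DMF, rt, undivided cell, aluminium anode, nickel-foam cathode, constant current (about 2.2 F/mol), 18 added over 6 h; then 1 M HCl, THF, 0 °C
Reagents that add atoms: none
Why: The cathode returns trivalent chromium to divalent chromium; two divalent chromium ions turn the allylic bromide into a σ-allylchromium species (trivalent chromium on C13) that adds through its γ-carbon C7 to the C6 aldehyde in a closed six-membered Zimmerman–Traxler transition state, and Me3SiCl silylates the chromium alkoxide so that the metal is released for the next cycle; the closest known reactions are the chromium-catalysed electroreductive Nozaki–Hiyama allylation and the CrCl2 cyclisation of ω-formyl 2-(bromomethyl)alk-2-enoates. Ring B closes 6-exo-trig by attack of C7 on the carbonyl carbon C6. The C6/C7 relationship is controlled by the alkene geometry: in the (E)-bromide the tether carbon C8 is trans to the chromium-bearing CH2 and so equatorial on the metallacyclic chair, which is fused to the forming carbocycle as in a trans-decalin and delivers C6–O and C7–C11 trans-diequatorial, whereas the (Z)-isomer would pass through the cis-fused array and give the axial C6 alkoxide. Both new centres are set relative to C5 by the carbocyclic chair that keeps isopropenyl equatorial and only the C10 methyl axial, so that C7 approaches the aldehyde face anti to the isopropenyl group. The step needs γ-regioselectivity (α-attack would require an eight-membered ring), retention of the alkene geometry (slow addition keeps the allylchromium species short-lived) and chemoselectivity (vinyl and isopropenyl are inert to allylchromium, and the non-basic medium should leave C5 untouched).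

Step 14
Reactants: 21 methyl 2-[(1S,2S,3S,4S)-4-ethenyl-2-hydroxy-4-methyl-3-(prop-1-en-2-yl)cyclohexyl]prop-2-enoate
Product: 22 (1S,2S,3S,6S)-3-ethenyl-6-(3-hydroxyprop-1-en-2-yl)-3-methyl-2-(prop-1-en-2-yl)cyclohexan-1-ol
Conditions: i-Bu2AlH (4 equiv), CH2Cl2, −78 to 0 °C; aq KNaC4H4O6 (potassium sodium tartrate)
Reagents that add atoms: none
Why: i-Bu2AlH reduces the 2-substituted acrylate by 1,2-addition to the allylic alcohol, and the isolated alkenes and the ring stereocentres are not affected.

Step 15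
Reactants: 22 (1S,2S,3S,6S)-3-ethenyl-6-(3-hydroxyprop-1-en-2-yl)-3-methyl-2-(prop-1-en-2-yl)cyclohexan-1-ol
Product: 23 (1R,2S,3S,6R)-3-ethenyl-6-[2-(hydroxymethyl)oxiran-2-yl]-3-methyl-2-(prop-1-en-2-yl)cyclohexan-1-ol (both epimers at the oxirane carbon C11)
Conditions: Ti(OiPr)4 (0.2 equiv), t-BuOOH, 4 Å molecular sieves, CH2Cl2, −20 °C
Reagents that add atoms: tert-butyl hydroperoxide, CC(C)(C)OO
Why: Hydroxyl-directed titanium alkoxide/hydroperoxide epoxidation (Katsuki–Sharpless type without tartrate) should oxidise only the alkene that is allylic to the primary alcohol, leaving vinyl and isopropenyl; the C11 configuration is irrelevant because step 16 removes that centre.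

Step 16
Reactants: 23 (1R,2S,3S,6R)-3-ethenyl-6-[2-(hydroxymethyl)oxiran-2-yl]-3-methyl-2-(prop-1-en-2-yl)cyclohexan-1-ol
Product: 24 2-[(1R,2R,3S,4S)-4-ethenyl-2-hydroxy-4-methyl-3-(prop-1-en-2-yl)cyclohexyl]propane-1,2,3-triol
Conditions: NaOH (0.5 M aq), t-BuOH, 70 °C
Reagents that add atoms: water, O
Why: Hydroxide opens the 2,2-disubstituted epoxide by SN2 attack at its CH2 terminus (the Payne rearrangement that accompanies it only exchanges the two CH2O arms), giving the C11 carbinol flanked by two CH2OH groups, so C11 is no longer a stereocentre.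

Step 17
Reactants: 24 2-[(1R,2R,3S,4S)-4-ethenyl-2-hydroxy-4-methyl-3-(prop-1-en-2-yl)cyclohexyl]propane-1,2,3-triol
Product: 25 2-[(1R,2R,3S,4S)-4-ethenyl-2-hydroxy-4-methyl-3-(prop-1-en-2-yl)cyclohexyl]-2-hydroxypropane-1,3-diyl diacetate
Conditions: AcCl (2.2 equiv), 2,4,6-collidine, CH2Cl2, −78 °C
Reagents that add atoms: acetyl chloride, CC(Cl)=O
Why: Kinetically selective acylation with acetyl chloride and a hindered pyridine base at low temperature should esterify the two primary hydroxyls and leave the flanked secondary C6–OH and the tertiary C11–OH free.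

**Compound list**

1 | geraniol, (2E)-3,7-dimethylocta-2,6-dien-1-ol | CC(C)=CCC/C(C)=C/CO | starting material
2 | 3-methylbut-2-enoic acid | CC(C)=CC(=O)O | starting material
3 | (2E)-3,7-dimethylocta-2,6-dien-1-yl 3-methylbut-2-enoate | CC(C)=CCC/C(C)=C/COC(=O)C=C(C)C | intermediate
4 | boron dienolate of 3: (4R,5R)-1,3-bis{[3,5-bis(trifluoromethyl)phenyl]sulfonyl}-2-{[1-(geranyloxy)-3-methylbuta-1,3-dien-1-yl]oxy}-4,5-diphenyl-1,3,2-diazaborolidine, isopropenyl cis to the geranyloxy oxygen | C=C(C)/C=C(/OB1N(S(=O)(=O)c2cc(cc(c2)C(F)(F)F)C(F)(F)F)[C@H](c2ccccc2)[C@@H](c2ccccc2)N1S(=O)(=O)c1cc(cc(c1)C(F)(F)F)C(F)(F)F)\OC/C=C(\C)CCC=C(C)C | intermediate (not isolated)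
5 | boron carboxylate of 6: (4R,5R)-1,3-bis{[3,5-bis(trifluoromethyl)phenyl]sulfonyl}-4,5-diphenyl-1,3,2-diazaborolidin-2-yl (2S,3S)-3-ethenyl-3,7-dimethyl-2-(prop-1-en-2-yl)oct-6-enoate | C=C[C@](C)(CCC=C(C)C)[C@@H](C(=O)OB1N(S(=O)(=O)c2cc(cc(c2)C(F)(F)F)C(F)(F)F)[C@H](c2ccccc2)[C@@H](c2ccccc2)N1S(=O)(=O)c1cc(cc(c1)C(F)(F)F)C(F)(F)F)C(=C)C | intermediate (not isolated)
6 | (2S,3S)-3-ethenyl-3,7-dimethyl-2-(prop-1-en-2-yl)oct-6-enoic acid | C=C[C@](C)(CCC=C(C)C)[C@@H](C(=O)O)C(=C)C | intermediate
7 | (2S,3S)-3-ethenyl-3,7-dimethyl-2-(prop-1-en-2-yl)oct-6-en-1-ol | C=C[C@](C)(CCC=C(C)C)[C@@H](CO)C(=C)C | intermediate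
8 | tert-butyl{[(2S,3S)-3-ethenyl-3,7-dimethyl-2-(prop-1-en-2-yl)oct-6-en-1-yl]oxy}dimethylsilane | C=C[C@](C)(CCC=C(C)C)[C@@H](CO[Si](C)(C)C(C)(C)C)C(=C)C | intermediate
9 | tert-butyl{[(2S,3S)-5-(3,3-dimethyloxiran-2-yl)-3-ethenyl-3-methyl-2-(prop-1-en-2-yl)pentyl]oxy}dimethylsilane (both epimers at the oxirane CH) | C=C[C@](C)(CCC1OC1(C)C)[C@@H](CO[Si](C)(C)C(C)(C)C)C(=C)C | intermediate
10 | (4S,5S)-5-{[(tert-butyldimethylsilyl)oxy]methyl}-4-ethenyl-4,6-dimethylhept-6-enal | C=C[C@](C)(CCC=O)[C@@H](CO[Si](C)(C)C(C)(C)C)C(=C)C | intermediate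
11 | tert-butyl{[(2S,3S)-3-ethenyl-3-methyl-2-(prop-1-en-2-yl)hept-6-yn-1-yl]oxy}dimethylsilane | C=C[C@](C)(CCC#C)[C@@H](CO[Si](C)(C)C(C)(C)C)C(=C)C | intermediate
12 | lithium acetylide of 11 | C=C[C@](C)(CCC#C[Li])[C@@H](CO[Si](C)(C)C(C)(C)C)C(=C)C | intermediate (not isolated)
13 | methyl (6S,7S)-7-{[(tert-butyldimethylsilyl)oxy]methyl}-6-ethenyl-6,8-dimethylnon-8-en-2-ynoate | C=C[C@](C)(CCC#CC(=O)OC)[C@@H](CO[Si](C)(C)C(C)(C)C)C(=C)C | intermediate
14 | methyl (2E,6S,7S)-2-[bis(2-methylpropyl)alumanyl]-7-{[(tert-butyldimethylsilyl)oxy]methyl}-6-ethenyl-6,8-dimethylnona-2,8-dienoate | C=C[C@](C)(CC/C=C(/[Al](CC(C)C)CC(C)C)C(=O)OC)[C@@H](CO[Si](C)(C)C(C)(C)C)C(=C)C | intermediate (not isolated)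
15 | methyl (2Z,6S,7S)-7-{[(tert-butyldimethylsilyl)oxy]methyl}-6-ethenyl-2-(hydroxymethyl)-6,8-dimethylnona-2,8-dienoate | C=C[C@](C)(CC/C=C(/CO)C(=O)OC)[C@@H](CO[Si](C)(C)C(C)(C)C)C(=C)C | intermediate
16 | methyl (2E,6S,7S)-2-(bromomethyl)-7-{[(tert-butyldimethylsilyl)oxy]methyl}-6-ethenyl-6,8-dimethylnona-2,8-dienoate | C=C[C@](C)(CC/C=C(/CBr)C(=O)OC)[C@@H](CO[Si](C)(C)C(C)(C)C)C(=C)C | intermediate
17 | methyl (2E,6S,7S)-2-(bromomethyl)-6-ethenyl-7-(hydroxymethyl)-6,8-dimethylnona-2,8-dienoate | C=C[C@](C)(CC/C=C(/CBr)C(=O)OC)[C@@H](CO)C(=C)C | intermediate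
18 | methyl (2E,6S,7S)-2-(bromomethyl)-6-ethenyl-7-formyl-6,8-dimethylnona-2,8-dienoate | C=C[C@](C)(CC/C=C(/CBr)C(=O)OC)[C@@H](C=O)C(=C)C | intermediate (key-step precursor)
19 | allylchromium dichloride from 18 (trivalent chromium on C13, solvent ligands omitted) | C=C[C@](C)(CC/C=C(/C[Cr](Cl)Cl)C(=O)OC)[C@@H](C=O)C(=C)C | intermediate (not isolated)
20 | methyl 2-[(1S,2S,3S,4S)-4-ethenyl-4-methyl-3-(prop-1-en-2-yl)-2-[(trimethylsilyl)oxy]cyclohexyl]prop-2-enoate | C=C[C@]1(C)CC[C@@H](C(=C)C(=O)OC)[C@H](O[Si](C)(C)C)[C@H]1C(=C)C | intermediate (not isolated)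
21 | methyl 2-[(1S,2S,3S,4S)-4-ethenyl-2-hydroxy-4-methyl-3-(prop-1-en-2-yl)cyclohexyl]prop-2-enoate | C=C[C@]1(C)CC[C@@H](C(=C)C(=O)OC)[C@H](O)[C@H]1C(=C)C | intermediate (key-step product)
22 | (1S,2S,3S,6S)-3-ethenyl-6-(3-hydroxyprop-1-en-2-yl)-3-methyl-2-(prop-1-en-2-yl)cyclohexan-1-ol | C=C[C@]1(C)CC[C@@H](C(=C)CO)[C@H](O)[C@H]1C(=C)C | intermediate
23 | (1R,2S,3S,6R)-3-ethenyl-6-[2-(hydroxymethyl)oxiran-2-yl]-3-methyl-2-(prop-1-en-2-yl)cyclohexan-1-ol (both epimers at the oxirane carbon) | C=C[C@]1(C)CC[C@@H](C2(CO)CO2)[C@H](O)[C@H]1C(=C)C | intermediate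
24 | 2-[(1R,2R,3S,4S)-4-ethenyl-2-hydroxy-4-methyl-3-(prop-1-en-2-yl)cyclohexyl]propane-1,2,3-triol | C=C[C@]1(C)CC[C@@H](C(O)(CO)CO)[C@H](O)[C@H]1C(=C)C | intermediate
25 | 2-[(1R,2R,3S,4S)-4-ethenyl-2-hydroxy-4-methyl-3-(prop-1-en-2-yl)cyclohexyl]-2-hydroxypropane-1,3-diyl diacetate (CNP0273389.1) | C=C[C@]1(C)CC[C@@H](C(O)(COC(C)=O)COC(C)=O)[C@H](O)[C@H]1C(=C)C | target

**Step count and risk**

Total step count: 17. Longest linear sequence: 17 (geraniol to 25).

The three steps most likely to fail:

Step 13. The ring closure may suffer from loss of the alkene geometry in the allylchromium species, which would feed the cis-fused closure and the C6 epimer. Direct cathodic reduction of the bromide (hydrodehalogenation, homocoupling) may also outrun the chromium cycle. The fallback replaces the allyl metal with a configurationally stable allylboronate and forms C6–C7 by intramolecular allylboration; it sets out from ynoate 13 and comes back at 21. Conjugate hydride addition to 13 (i-Bu2AlH, HMPA, catalytic MeCu, THF) and capture of the α-metallated acrylate with 2-(iodomethyl)-4,4,5,5-tetramethyl-1,3,2-dioxaborolane should give methyl (2Z,6S,7S)-7-{[(tert-butyldimethylsilyl)oxy]methyl}-6-ethenyl-6,8-dimethyl-2-[(4,4,5,5-tetramethyl-1,3,2-dioxaborolan-2-yl)methyl]nona-2,8-dienoate F1, with the boryl-bearing CH2 trans to the chain. Pyridinium p-toluenesulfonate in MeOH frees the primary alcohol, methyl (2Z,6S,7S)-6-ethenyl-7-(hydroxymethyl)-6,8-dimethyl-2-[(4,4,5,5-tetramethyl-1,3,2-dioxaborolan-2-yl)methyl]nona-2,8-dienoate F2. Dess–Martin oxidation gives methyl (2Z,6S,7S)-6-ethenyl-7-formyl-6,8-dimethyl-2-[(4,4,5,5-tetramethyl-1,3,2-dioxaborolan-2-yl)methyl]nona-2,8-dienoate F3. This aldehyde should close ring B through the chair-like closed transition state of allylboration, on standing or with catalytic Sc(OTf)3, with the same trans-diequatorial outcome, and hydrolysis of the borate returns hydroxy ester 21.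

Step 9. The hydroalumination and hydroxymethylation may be eroded by 1,2-reduction of the ester, by incomplete capture of the α-alumino acrylate by formaldehyde, or by loss of its geometry through an aluminium allenolate. The fallback builds the trisubstituted alkene by olefination and cross-coupling; it sets out from aldehyde 10 and comes back at 15. A Still–Gennari-type Horner–Wadsworth–Emmons reaction of 10 with methyl 2-[bis(2,2,2-trifluoroethoxy)phosphoryl]-2-bromoacetate (KN(SiMe3)2, 18-crown-6, THF, −78 °C) should give methyl (2E,6S,7S)-2-bromo-7-{[(tert-butyldimethylsilyl)oxy]methyl}-6-ethenyl-6,8-dimethylnona-2,8-dienoate F4, with the chain cis to the ester. Stille coupling with Bu3SnCH2OH (Pd(PPh3)4, dioxane, 90 °C) then replaces bromine by hydroxymethyl with retention and gives 15.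

Step 16. Under hydroxide the C6 alkoxide may attack the epoxide intramolecularly and form a cyclic ether in competition with external opening at the CH2 terminus. The fallback opens the epoxide under non-basic, titanium-templated conditions; it sets out from epoxy diol 23 and comes back at 24. Ti(OiPr)4 and benzoic acid in CH2Cl2 should deliver benzoate to the CH2 terminus and give 2-[(1R,2R,3S,4S)-4-ethenyl-2-hydroxy-4-methyl-3-(prop-1-en-2-yl)cyclohexyl]-2,3-dihydroxypropyl benzoate F5 as a mixture of epimers at the carbinol carbon. K2CO3 in MeOH then removes the benzoyl group and returns tetraol 24.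

**Further compounds**

F1 | step 13 | methyl (2Z,6S,7S)-7-{[(tert-butyldimethylsilyl)oxy]methyl}-6-ethenyl-6,8-dimethyl-2-[(4,4,5,5-tetramethyl-1,3,2-dioxaborolan-2-yl)methyl]nona-2,8-dienoate | C=C[C@](C)(CC/C=C(/CB1OC(C)(C)C(C)(C)O1)C(=O)OC)[C@@H](CO[Si](C)(C)C(C)(C)C)C(=C)C
F2 | step 13 | methyl (2Z,6S,7S)-6-ethenyl-7-(hydroxymethyl)-6,8-dimethyl-2-[(4,4,5,5-tetramethyl-1,3,2-dioxaborolan-2-yl)methyl]nona-2,8-dienoate | C=C[C@](C)(CC/C=C(/CB1OC(C)(C)C(C)(C)O1)C(=O)OC)[C@@H](CO)C(=C)C
F3 | step 13 | methyl (2Z,6S,7S)-6-ethenyl-7-formyl-6,8-dimethyl-2-[(4,4,5,5-tetramethyl-1,3,2-dioxaborolan-2-yl)methyl]nona-2,8-dienoate | C=C[C@](C)(CC/C=C(/CB1OC(C)(C)C(C)(C)O1)C(=O)OC)[C@@H](C=O)C(=C)C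
F4 | step 9 | methyl (2E,6S,7S)-2-bromo-7-{[(tert-butyldimethylsilyl)oxy]methyl}-6-ethenyl-6,8-dimethylnona-2,8-dienoate | C=C[C@](C)(CC/C=C(/Br)C(=O)OC)[C@@H](CO[Si](C)(C)C(C)(C)C)C(=C)C
F5 | step 16 | 2-[(1R,2R,3S,4S)-4-ethenyl-2-hydroxy-4-methyl-3-(prop-1-en-2-yl)cyclohexyl]-2,3-dihydroxypropyl benzoate (both epimers at the carbinol carbon) | C=C[C@]1(C)CC[C@@H](C(O)(CO)COC(=O)c2ccccc2)[C@H](O)[C@H]1C(=C)C
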